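The runs were computed from invented constants, noise included.

**Count first.** I decide to count Q against G before I read any curve. These are the flasks and what is asked:

common to all: Z 0.20 M; Q 40 µM

| run | G | temperature | remark | time |
|---|---|---|---|---|
| theta | 42 µM | 25 °C | the very flask that is asked about, followed so far |  |
| epsilon | 63 µM | 20 °C | run made earlier |  |
| flask | 42 µM | 25 °C |  | 80 min |

| run | time / min | E / % |
|---|---|---|
| theta | 6.00 | 20.1 |
| theta | 12.0 | 23.1 |
| theta | 25.0 | 22.8 |
| theta | 40.0 | 21.4 |
| theta | 80.0 | 21.5 |
| epsilon | 1.33 | 7.9 |
| epsilon | 2.50 | 9.0 |
| epsilon | 4.00 | 7.7 |
| epsilon | 5.00 | 8.1 |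
| epsilon | 6.00 | 8.2 |

(standard deviation of a reading: 1 percentage point)

- E, in percent of the Z first charged, at 80 min
- the option that brings most further E ("none" if no option brings more than 2 percentage points) (ash / cedar / elm / larch / none)
- E present, with what was taken out counted in, in percent of the Z first charged, after elm
- E present, with what was taken out counted in, in percent of the Z first charged, after larch

- removed E is counted in
- additions bring no volume worth counting

- ash: at 80 min add Q, 50.0% of the amount charged, then wait 80 min
- cedar: change nothing and wait 80 min more
- elm: at 80 min take out 90% of the E then present, then wait 80 min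
- larch: at 80 min raise the temperature by 15 K, then wait 80 min

**The margin.** In the theta flask, which is the asked flask followed so far, G exceeds Q by 2.00 µM. I call G charged less Q charged the margin. If each G removes one Q, a positive margin makes Q the limiting reagent of that removal, and a later dose of Q larger than the margin should outlast the G that stays.

**First estimate.** The last four theta readings average 22.2%, so I expect about that at the asked time. The first reading, 20.1% at 6.00 min, puts the time constant of the rise near 2.54 min, a reading with its scatter. The asked 80 min is far longer than that, about 31.5 time constants.

**Equilibrium?** A level may be an equilibrium, and then fresh Q brings nothing. But the colder epsilon flask, with 63 µM of G, stands at 7.9% by 1.33 min, an earlier reading than theta's first, and it stays there within the scatter. A colder approach to equilibrium should be slower, so I read the level as a stalled catalyst.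

**G used up?** Perhaps G is not consumed, and then the margin means nothing. Even so, I grant the ash dose of 20.0 µM a plateau in proportion, 11 percentage points, which is more than the 2 points threshold. So ash stands either way. If G is consumed, the dose is ten times the margin and can bring far more. A stalled catalyst should make nothing under cedar, elm or larch.

**The forecast.** The forecast agrees with me: 22% now (21% to 23%), ash as best, 22% after elm (21% to 23.5%) and 22% after larch (21% to 24.5%). Its ground is that “the plateau marks dead enzyme rather than equilibrium”.

**The result.** The asked flask gives 22.2%. Ash brings 77 points, the most of the options, elm ends at 22.2% and larch at 22.2%. So the flask is stalled, with 77.8% of its Z still free and Q at 0%.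

    Q → D (k = 8.90 × 10⁻⁵ /s, Ea = 270 kJ/mol)
    Z + Q → E + Q, rate k2*[Z]^2*[Q]/(1 + ([Z]/Kh2)^2) (31.0 mM, k = 24000 /M²/s, Ea = 26.0 kJ/mol)
    Q → J (k = 2.10 × 10⁻⁴ /s, Ea = 91.0 kJ/mol)
    Q + G → L (k = 1400 /M/s, Ea = 40.0 kJ/mol)
    (constants at 25 °C)

**Margin again.** At 80.0 min the asked flask holds 2.59 µM of G, which is the margin of 2.00 µM plus the 0.595 µM of Q that went to D and J instead of L. The ash dose of 20.0 µM is larger than that G. The step from Q + G to L is the largest single effect on the gain: without that step, ash gains 0.099 points instead of 77 points.

**Second flask.** In a neighbour of the asked flask charged with 1.0 × 10⁻⁴ M of Q, the margin becomes −58.0 µM, so Q should outlast G. At 80.0 min that neighbour has G at 0% of its charge, Q still at 13.8% of its charge and E at 99.9% of the Z charged.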